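**Retrosynthetic overview**
1. The only ring, the 14-membered one, is closed at C1–C2 of an open-chain C20 enal by a catalytic asymmetric carbonyl-ene macrocyclization. It copies the cembrene synthase step (the terminal isopropylidene attacks the electrophilic C2, proton loss gives the isopropenyl group) and sets C1 and C2; acetylation and desilylation then give the target.
2. The enal comes from a C2–C7 aldehyde and a C8–C17 enol triflate by asymmetric Nozaki–Hiyama–Kishi coupling (C7–C8 bond, sets C7). The 7-oxygen and the 8(19)-methylene are therefore in place before ring closure, which also shuts off six-ring ene closure.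
3. The aldehyde comes from 2-butyne-1,4-diol and an acetal Grignard reagent (anti-carbomagnesiation fixes the 3,4-olefin geometry), with the two CH2OH groups told apart by diacetylation and lipase hydrolysis. The triflate comes from (E)-geranylacetone.
4. Ring order: one ring, formed in step 9.

Assumption: the enantiomer written for the chiral ligand (step 6) and the chiral acid (step 9) is taken to give the required sense; both are available in either mirror-image form and the other is used if the sense proves opposite.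
Numbering: cembrane numbers are used for all compounds, open-chain ones included (C1 carries the isopropenyl group, C2 the ring acetate, C18 is the CH2OAc carbon on C4, C19 the methylene on C8).

**Step 1**
Reactants: 1 2-butyne-1,4-diol; 2 [2-(1,3-dioxan-2-yl)ethyl]magnesium bromide (4 equiv)
Product: 3 (2E)-2-[2-(1,3-dioxan-2-yl)ethyl]but-2-ene-1,4-diol
Conditions: CuI (10 mol %), THF, 0 °C → reflux; aq. NH4Cl
Reagents that add atoms: none
Why: Copper-catalysed anti-carbomagnesiation of a propargylic alkoxide (Duboudin reaction): the alkyl group adds next to the directing alkoxide and magnesium sits on the other alkyne carbon in a five-membered chelate, so after protonation the new chain is cis to the distal CH2OH (the C3=C4 geometry of the target), and the bis-alkoxide cannot eliminate to an allene.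

**Step 2**
Reactants: 3 (2E)-2-[2-(1,3-dioxan-2-yl)ethyl]but-2-ene-1,4-diol
Product: 4 (2E)-2-[2-(1,3-dioxan-2-yl)ethyl]but-2-ene-1,4-diyl diacetate
Conditions: Ac2O, pyridine, DMAP (cat.), CH2Cl2, 0 °C → rt
Reagents that add atoms: acetic anhydride, CC(=O)OC(C)=O
Why: DMAP-catalysed acylation of both primary allylic alcohols; the alkene is untouched and no stereocentre is involved.

**Step 3**
Reactants: 4 (2E)-2-[2-(1,3-dioxan-2-yl)ethyl]but-2-ene-1,4-diyl diacetate
Product: 5 (2E)-2-(3-oxopropyl)but-2-ene-1,4-diyl diacetate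
Conditions: TFA/H2O (1:1), CHCl3, 0 °C → rt
Reagents that add atoms: water, O
Why: Acid-catalysed acetal hydrolysis through the oxocarbenium ion frees the C7 aldehyde, while the primary acetates survive cold aqueous TFA.

**Step 4**
Reactants: 5 (2E)-2-(3-oxopropyl)but-2-ene-1,4-diyl diacetate
Product: 6 (2E)-4-hydroxy-2-(3-oxopropyl)but-2-en-1-yl acetate
Conditions: Pseudomonas cepacia lipase (Amano PS), pH 7 phosphate buffer/acetone, 25 °C, stopped at 1 equiv of acid released
Reagents that add atoms: none
Why: Lipase-catalysed regioselective ester hydrolysis: the enzyme cleaves the less hindered acetate on the CH= side (C2–O) and leaves the acetate geminal to the side chain (C18), as it does with 2-methylbut-2-ene-1,4-diyl diacetate.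

**Step 5**
Reactants: 7 (5E)-6,10-dimethylundeca-5,9-dien-2-one ((E)-geranylacetone)
Product: 9 (5E)-6,10-dimethylundeca-1,5,9-trien-2-yl trifluoromethanesulfonate, via lithium enolate 8 (not isolated)
Conditions: LiN(iPr)2, THF, −78 °C; PhNTf2, −78 → 0 °C; aq. NH4Cl
Reagents that add atoms: N-phenylbis(trifluoromethanesulfonimide), O=S(=O)(N(c1ccccc1)S(=O)(=O)C(F)(F)F)C(F)(F)F
Why: Kinetic deprotonation of the methyl ketone on the CH3 side by the hindered amide base, then O-triflation (enol triflate formation), gives the 2-triflyloxy-1-alkene that becomes C8=C19; the 5E olefin is untouched.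

**Step 6**
Reactants: 6 (2E)-4-hydroxy-2-(3-oxopropyl)but-2-en-1-yl acetate; 9 (5E)-6,10-dimethylundeca-1,5,9-trien-2-yl trifluoromethanesulfonate
Product: 10 (2E)-4-hydroxy-2-[(3R,7E)-3-hydroxy-8,12-dimethyl-4-methylidenetrideca-7,11-dien-1-yl]but-2-en-1-yl acetate
Conditions: CrCl2 (3 equiv), N-{2-[(4S)-4-isopropyl-4,5-dihydrooxazol-2-yl]-6-methylphenyl}methanesulfonamide (3.3 equiv), Et3N, NiCl2 (5 mol %), THF, rt
Reagents that add atoms: none
Why: Asymmetric Nozaki–Hiyama–Kishi coupling: nickel inserts into the enol triflate, transmetalation gives a 2-alkenylchromium species that adds only to the aldehyde (free OH and acetate are tolerated), and the chiral sulfonamide on chromium selects the aldehyde face to give the (R)-carbinol at C7.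

**Step 7**
Reactants: 10 (2E)-4-hydroxy-2-[(3R,7E)-3-hydroxy-8,12-dimethyl-4-methylidenetrideca-7,11-dien-1-yl]but-2-en-1-yl acetate
Product: 11 (2E)-2-[(3R,7E)-3-hydroxy-8,12-dimethyl-4-methylidenetrideca-7,11-dien-1-yl]-4-oxobut-2-en-1-yl acetate
Conditions: TEMPO (10 mol %), PhI(OAc)2 (1.1 equiv), CH2Cl2, rt
Reagents that add atoms: none
Why: Oxoammonium (TEMPO/PhI(OAc)2) oxidation is strongly selective for primary over secondary alcohols, so only the primary allylic alcohol becomes the enal; the alkene geometry and C7 are kept.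

**Step 8**
Reactants: 11 (2E)-2-[(3R,7E)-3-hydroxy-8,12-dimethyl-4-methylidenetrideca-7,11-dien-1-yl]-4-oxobut-2-en-1-yl acetate
Product: 12 (2E)-2-[(3R,7E)-3-{[tert-butyl(dimethyl)silyl]oxy}-8,12-dimethyl-4-methylidenetrideca-7,11-dien-1-yl]-4-oxobut-2-en-1-yl acetate
Conditions: TBSCl, imidazole, DMF, rt
Reagents that add atoms: tert-butyldimethylsilyl chloride, CC(C)(C)[Si](C)(C)Cl
Why: Imidazole-mediated silylation of the secondary allylic alcohol (silyl ether protection) is mild enough not to enolize the enal and leaves C7 untouched.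

**Step 9**
Reactants: 12 (2E)-2-[(3R,7E)-3-{[tert-butyl(dimethyl)silyl]oxy}-8,12-dimethyl-4-methylidenetrideca-7,11-dien-1-yl]-4-oxobut-2-en-1-yl acetate
Product: 14 (1R,2S,3E,7R,11E)-7-(tert-butyldimethylsilyloxy)cembra-3,8(19),11,15-tetraene-2,18-diyl diacetate, via ring-closed C2 alcohol 13 (not isolated)
Conditions: (S,S)-IDPi acid (chiral imidodiphosphorimidate: two 3,3'-diaryl-BINOL phosphorus units bridged by N, each P=N–SO2CF3; 20 mol %), CH2Cl2, −30 °C, syringe-pump addition of 12 to 2 mM; then Et3N, Ac2O, DMAP, −30 → 0 °C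
Reagents that add atoms: acetic anhydride, CC(=O)OC(C)=O
Why: Proposed new method: asymmetric carbonyl-ene (Prins-type) macrocyclization, in which the confined chiral Brønsted acid activates the enal, the terminal isopropylidene (the most nucleophilic and least hindered alkene; six-ring closure is impossible because C7/C8 are already oxidized) attacks C2 and a methyl proton is lost to give the isopropenyl group as in the cembrene synthase step, a chair-like six-membered transition state with both chain ends pseudo-equatorial gives the trans C1/C2 relationship and the catalyst pocket picks the aldehyde face to set (1R,2S), the closest known reaction types being the IDPi-catalysed carbonyl-ene cyclization of neral to isopiperitenol and the SnCl4-induced 14-ring closure of geranylgeranoyl chloride, and the alcohol is acetylated in the same flask.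

**Step 10**
Reactants: 14 (1R,2S,3E,7R,11E)-7-(tert-butyldimethylsilyloxy)cembra-3,8(19),11,15-tetraene-2,18-diyl diacetate
Product: 15 (1R,2S,3E,7R,11E)-7-hydroxycembra-3,8(19),11,15-tetraene-2,18-diyl diacetate (target)
Conditions: HF·pyridine, THF/pyridine, 0 °C → rt
Reagents that add atoms: none
Why: Fluoride-mediated desilylation with buffered HF·pyridine cleaves only the Si–O bond; both acetates, the exocyclic alkenes and all three stereocentres are untouched.

**Compound list**
1 | 2-butyne-1,4-diol | OCC#CCO | starting material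
2 | [2-(1,3-dioxan-2-yl)ethyl]magnesium bromide | Br[Mg]CCC1OCCCO1 | starting material
3 | (2E)-2-[2-(1,3-dioxan-2-yl)ethyl]but-2-ene-1,4-diol (the two CH2OH trans) | OC/C=C(/CO)CCC1OCCCO1 | intermediate
4 | (2E)-2-[2-(1,3-dioxan-2-yl)ethyl]but-2-ene-1,4-diyl diacetate | CC(=O)OC/C=C(/COC(C)=O)CCC1OCCCO1 | intermediate
5 | (2E)-2-(3-oxopropyl)but-2-ene-1,4-diyl diacetate | CC(=O)OC/C=C(/COC(C)=O)CCC=O | intermediate
6 | (2E)-4-hydroxy-2-(3-oxopropyl)but-2-en-1-yl acetate | OC/C=C(/COC(C)=O)CCC=O | intermediate
7 | (5E)-6,10-dimethylundeca-5,9-dien-2-one ((E)-geranylacetone) | CC(=O)CC/C=C(\C)CCC=C(C)C | starting material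
8 | lithium (5E)-6,10-dimethylundeca-1,5,9-trien-2-olate | [Li]OC(=C)CC/C=C(\C)CCC=C(C)C | intermediate
9 | (5E)-6,10-dimethylundeca-1,5,9-trien-2-yl trifluoromethanesulfonate | C=C(OS(=O)(=O)C(F)(F)F)CC/C=C(\C)CCC=C(C)C | intermediate
10 | (2E)-4-hydroxy-2-[(3R,7E)-3-hydroxy-8,12-dimethyl-4-methylidenetrideca-7,11-dien-1-yl]but-2-en-1-yl acetate | OC/C=C(/COC(C)=O)CC[C@@H](O)C(=C)CC/C=C(\C)CCC=C(C)C | intermediate
11 | (2E)-2-[(3R,7E)-3-hydroxy-8,12-dimethyl-4-methylidenetrideca-7,11-dien-1-yl]-4-oxobut-2-en-1-yl acetate (CHO cis to the long chain) | O=C/C=C(/COC(C)=O)CC[C@@H](O)C(=C)CC/C=C(\C)CCC=C(C)C | intermediate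
12 | (2E)-2-[(3R,7E)-3-{[tert-butyl(dimethyl)silyl]oxy}-8,12-dimethyl-4-methylidenetrideca-7,11-dien-1-yl]-4-oxobut-2-en-1-yl acetate | O=C/C=C(/COC(C)=O)CC[C@@H](O[Si](C)(C)C(C)(C)C)C(=C)CC/C=C(\C)CCC=C(C)C | intermediate
13 | (1R,2S,3E,7R,11E)-7-(tert-butyldimethylsilyloxy)-2-hydroxycembra-3,8(19),11,15-tetraen-18-yl acetate (14-membered ring; OH and isopropenyl trans) | C=C1CC/C=C(\C)CC[C@H](C(=C)C)[C@@H](O)/C=C(/COC(C)=O)CC[C@H]1O[Si](C)(C)C(C)(C)C | intermediate
14 | (1R,2S,3E,7R,11E)-7-(tert-butyldimethylsilyloxy)cembra-3,8(19),11,15-tetraene-2,18-diyl diacetate | C=C1CC/C=C(\C)CC[C@H](C(=C)C)[C@@H](OC(C)=O)/C=C(/COC(C)=O)CC[C@H]1O[Si](C)(C)C(C)(C)C | intermediate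
15 | (1R,2S,3E,7R,11E)-7-hydroxycembra-3,8(19),11,15-tetraene-2,18-diyl diacetate | C=C1CC/C=C(\C)CC[C@H](C(=C)C)[C@@H](OC(C)=O)/C=C(/COC(C)=O)CC[C@H]1O | target

**Totals**
Total steps: 10. Longest linear sequence: 9 (steps 1–4 and 6–10).

**Steps most likely to fail**

Step 1 (a functionalized primary alkyl Grignard reagent may add sluggishly to the poorly soluble bis-alkoxide). The fallback sets out from 1 and comes back at 4. Trans-hydroalumination of 1 with NaAlH2(OCH2CH2OCH3)2 in THF and quenching with I2 gives (2Z)-2-iodobut-2-ene-1,4-diol F1. Ac2O/pyridine turns it into (2Z)-2-iodobut-2-ene-1,4-diyl diacetate F2. Negishi coupling of F2 (Pd(dppf)Cl2, THF) with [2-(1,3-dioxan-2-yl)ethyl]zinc bromide F3, made from 2 and ZnBr2, replaces iodine with retention of geometry and gives 4.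

Step 6 (face selectivity of the chromium addition with an enol triflate and a substrate carrying a free OH and an allylic acetate). The fallback sets out from 5 and 9 and comes back at 10. Ligand-free CrCl2/NiCl2 coupling of 5 with 9 in DMF gives racemic (2E)-2-[(7E)-3-hydroxy-8,12-dimethyl-4-methylidenetrideca-7,11-dien-1-yl]but-2-ene-1,4-diyl diacetate F4. Dess–Martin periodinane oxidizes it to the α-methylene ketone (2E)-2-[(7E)-8,12-dimethyl-4-methylidene-3-oxotrideca-7,11-dien-1-yl]but-2-ene-1,4-diyl diacetate F5. Reduction with (S)-2-methyl-CBS-oxazaborolidine/catecholborane at −78 °C (alkenyl as the large group) gives the (3R)-alcohol (2E)-2-[(3R,7E)-3-hydroxy-8,12-dimethyl-4-methylidenetrideca-7,11-dien-1-yl]but-2-ene-1,4-diyl diacetate F6. The lipase hydrolysis of step 4 then removes the acetate on the CH= side and gives 10.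

Step 9 (the riskiest: no carbonyl-ene closure of a 14-membered ring is known; oligomers, ten-ring closure onto the 11,12-olefin or low selectivity are possible). The fallback sets out from 12 and comes back at 13. It closes the same C1–C2 bond by an intramolecular Nozaki–Hiyama allylation. SeO2 (cat.)/t-BuOOH oxidizes the terminal (E)-methyl of 12 to (2E)-2-[(3R,7E,11E)-3-{[tert-butyl(dimethyl)silyl]oxy}-13-hydroxy-8,12-dimethyl-4-methylidenetrideca-7,11-dien-1-yl]-4-oxobut-2-en-1-yl acetate F7. CBr4/PPh3 gives the allylic bromide (2E)-2-[(3R,7E,11E)-13-bromo-3-{[tert-butyl(dimethyl)silyl]oxy}-8,12-dimethyl-4-methylidenetrideca-7,11-dien-1-yl]-4-oxobut-2-en-1-yl acetate F8. CrCl2 with the ligand N-[2-(4-isopropyl-4,5-dihydrooxazol-2-yl)-6-methylphenyl]methanesulfonamide (enantiomer as required for 13) in THF at high dilution forms the allylchromium reagent, which adds through its γ-carbon (C1) to the enal in a chair transition state to give the anti adduct, that is the trans (1R,2S) alcohol 13 with the isopropenyl group. Alcohol 13 is then acetylated to 14 as in step 9.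

**Further compounds**
F1 | step 1 | (2Z)-2-iodobut-2-ene-1,4-diol | OC/C=C(\I)CO
F2 | step 1 | (2Z)-2-iodobut-2-ene-1,4-diyl diacetate | CC(=O)OC/C=C(\I)COC(C)=O
F3 | step 1 | [2-(1,3-dioxan-2-yl)ethyl]zinc bromide | Br[Zn]CCC1OCCCO1
F4 | step 6 | (2E)-2-[(7E)-3-hydroxy-8,12-dimethyl-4-methylidenetrideca-7,11-dien-1-yl]but-2-ene-1,4-diyl diacetate (racemic) | CC(=O)OC/C=C(/COC(C)=O)CCC(O)C(=C)CC/C=C(\C)CCC=C(C)C
F5 | step 6 | (2E)-2-[(7E)-8,12-dimethyl-4-methylidene-3-oxotrideca-7,11-dien-1-yl]but-2-ene-1,4-diyl diacetate | CC(=O)OC/C=C(/COC(C)=O)CCC(=O)C(=C)CC/C=C(\C)CCC=C(C)C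
F6 | step 6 | (2E)-2-[(3R,7E)-3-hydroxy-8,12-dimethyl-4-methylidenetrideca-7,11-dien-1-yl]but-2-ene-1,4-diyl diacetate | CC(=O)OC/C=C(/COC(C)=O)CC[C@@H](O)C(=C)CC/C=C(\C)CCC=C(C)C
F7 | step 9 | (2E)-2-[(3R,7E,11E)-3-{[tert-butyl(dimethyl)silyl]oxy}-13-hydroxy-8,12-dimethyl-4-methylidenetrideca-7,11-dien-1-yl]-4-oxobut-2-en-1-yl acetate | O=C/C=C(/COC(C)=O)CC[C@@H](O[Si](C)(C)C(C)(C)C)C(=C)CC/C=C(\C)CC/C=C(\C)CO
F8 | step 9 | (2E)-2-[(3R,7E,11E)-13-bromo-3-{[tert-butyl(dimethyl)silyl]oxy}-8,12-dimethyl-4-methylidenetrideca-7,11-dien-1-yl]-4-oxobut-2-en-1-yl acetate | O=C/C=C(/COC(C)=O)CC[C@@H](O[Si](C)(C)C(C)(C)C)C(=C)CC/C=C(\C)CC/C=C(\C)CBr
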